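**Retrosynthetic overview**

1. Target 22 ⇒ enal 21 (aldehyde to acid last) ⇒ allylic alcohol 18 + (Z)-p-coumaric acid 20 (Mitsunobu ester bond); 20 ⇐ photoisomerisation of 19.
2. 18 ⇒ enol triflate 16 + Bu3SnCH2OH 17 (C4–C15 by Stille coupling); 16 ⇒ trans-decalone 12 (kinetic triflation, then SeO2 oxidation of the isopropenyl methyl).
3. 12 ⇒ cis-fused keto-dithioketal 8 (C9 deoxygenation, dithiane hydrolysis, C5 epimerisation to the trans ring fusion).
4. Key disconnection: 8 ⇒ (S)-carvone 5 + lithiated 2-(3-chloropropyl)-1,3-dithiane 6, a C4 acyl-anion equivalent. 1,4-Addition makes C4–C5, then the enolate is alkylated at C10 by the tethered chloride (C10–C1).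
5. Ring order: ring B comes intact from carvone with the C7 stereocentre; ring A is closed in the key annulation, which also sets the C10 quaternary centre.

Assumption: locants follow eudesmane numbering (ring A = C1–C5 and C10; ring B = C5–C10; C14 = methyl on C10; C15 = carbon on C4; C11–C13 = side chain on C7), and the target is the (5R,7R,10R) isomer given by the SMILES.

**Route**

Step 1
Reactants: 1 1,3-dithiane; 2 1-bromo-3-chloropropane
Product: 4 2-(3-chloropropyl)-1,3-dithiane, via 2-lithio-1,3-dithiane 3 (not isolated)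
Conditions: n-BuLi, THF, −30 °C; then 2, −78 °C to rt
Reagents that add atoms: none
Why: Corey–Seebach alkylation, in which the lithio-dithiane displaces bromide much faster than chloride, so the chloride is kept for the annulation; no stereocentre is formed.

Step 2
Reactants: 4 2-(3-chloropropyl)-1,3-dithiane; 5 (S)-(+)-carvone
Product: 8 (5S,7S,10S)-4,4-(propane-1,3-diyldisulfanediyl)-15-nor-eudesm-11-en-9-one (cis-fused decalin with a spiro-1,3-dithiane at C4), via lithio-dithiane 6 (not isolated), via lithium enolate 7 (not isolated)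
Conditions: t-BuLi, THF/HMPA (9:1), −78 °C, 10 min; 5, −78 °C, 1 h; then rt, 12 h
Reagents that add atoms: none
Why: Michael-initiated ring closure with a Corey–Seebach acyl-anion equivalent: in THF/HMPA the lithio-dithiane adds 1,4 to carvone axially and anti to the C7 isopropenyl group (sets C5, at this stage with C4 on the non-natural face), and the regiospecific enolate, whose C5 substituent is held pseudoaxial by allylic 1,2-strain with the C10 methyl, is alkylated on that same face by the tethered chloride, closing a cis-fused ring A and setting the C10 quaternary centre with methyl syn to isopropenyl (the natural C10 configuration).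

Step 3
Reactants: 8 cis-fused spiro-dithiane ketone
Product: 10 (5S,7R,10R)-4,4-(propane-1,3-diyldisulfanediyl)-15-nor-eudesm-11-ene, via hydrazone 9 (not isolated)
Conditions: N2H4·H2O, KOH, diethylene glycol, 130 °C then 200 °C
Reagents that add atoms: none
Why: Wolff–Kishner (Huang-Minlon) reduction removes the C9 carbonyl, which was needed only to activate carvone; the dithioketal, the isopropenyl group and all three stereocentres are inert because C10 is quaternary and C5 and C7 are not enolisable.

Step 4
Reactants: 10 deoxygenated spiro-dithiane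
Product: 12 (5R,7R,10R)-15-nor-eudesm-11-en-4-one (trans-fused; 5α-H anti to the 10β-methyl), via cis-fused ketone 11 (not isolated)
Conditions: MeI, NaHCO3, MeCN/H2O (9:1), 45 °C; then NaOMe, MeOH, rt
Reagents that add atoms: water, O
Why: S-methylation and hydrolysis (Fétizon-type dithiane cleavage) unmask the C4 ketone, and methoxide then epimerises C5 through the enolate to the trans-fused decalone, expected to be the more stable isomer (all-chair with equatorial C7 isopropenyl, whereas the cis isomer must carry C4 axial on ring B), which gives the natural 5α-H.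

Step 5
Reactants: 12 trans-fused C4 ketone
Product: 14 (5R,7R,10S)-15-nor-eudesma-3,11-dien-4-yl trifluoromethanesulfonate, via lithium enolate 13 (not isolated)
Conditions: LiN(iPr)2, THF, −78 °C; PhNTf2, −78 to 0 °C
Reagents that add atoms: N-phenylbis(trifluoromethanesulfonimide), O=S(=O)(N(c1ccccc1)S(=O)(=O)C(F)(F)F)C(F)(F)F
Why: kinetic deprotonation by the hindered amide takes the C3 methylene proton rather than the ring-fusion C5–H next to the quaternary carbon, and O-triflation of this enolate fixes the C3=C4 position without touching C5.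

Step 6
Reactants: 14 enol triflate
Product: 16 (5R,7R,10S)-12-oxo-15-nor-eudesma-3,11(13)-dien-4-yl trifluoromethanesulfonate, via allylic alcohol 15 (not isolated)
Conditions: SeO2 (1.2 equiv), 1,4-dioxane/H2O (30:1), 80 °C
Reagents that add atoms: selenium dioxide, O=[Se]=O
Why: Riley allylic oxidation (ene reaction, then 2,3-sigmatropic shift) oxidises the methyl group of the 1,1-disubstituted isopropenyl alkene to the alcohol and on to the enal, while the electron-poor enol-triflate double bond does not enter the ene step.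

Step 7
Reactants: 16 enal enol triflate; 17 (tributylstannyl)methanol
Product: 18 (5R,7R,10R)-15-hydroxyeudesma-3,11(13)-dien-12-al
Conditions: Pd(PPh3)4 (5 mol %), LiCl (3 equiv), 1,4-dioxane, 90 °C
Reagents that add atoms: none
Why: Migita–Kosugi–Stille coupling in which the α-hydroxy stannane acts as a hydroxymethyl-anion equivalent and joins C15 to the former carbonyl carbon C4 with the double bond held at C3=C4; the enal is inert to zerovalent palladium and to the stannane.

Step 8
Reactants: 19 (E)-p-coumaric acid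
Product: 20 (Z)-p-coumaric acid
Conditions: hν (310–365 nm), MeOH, rt; chromatography in the dark, 19 recycled
Reagents that add atoms: none
Why: photochemical E-to-Z isomerisation of the cinnamate chromophore gives a photostationary mixture from which the Z acid is separated.

Step 9
Reactants: 18 hydroxy enal; 20 (Z)-p-coumaric acid
Product: 21 (5R,7R,10R)-15-[(Z)-4-hydroxycinnamoyloxy]eudesma-3,11(13)-dien-12-al
Conditions: PPh3, DIAD, THF, 0 °C to rt, dark
Reagents that add atoms: none
Why: Mitsunobu esterification, in which the primary allylic alcohol is activated as its alkoxyphosphonium ion and displaced directly (SN2) by the carboxylate, which reacts in preference to the much less acidic phenol; the Z double bond and the enal are untouched.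

Step 10
Reactants: 21 coumarate enal
Product: 22 (5R,7R,10R)-15-[(Z)-4-hydroxycinnamoyloxy]eudesma-3,11(13)-dien-12-oic acid (CNP0183482.1)
Conditions: NaClO2, NaH2PO4, 2-methyl-2-butene (excess), t-BuOH/H2O, 0 °C to rt, dark
Reagents that add atoms: sodium chlorite, [Na+].[O-]Cl=O
Why: Pinnick oxidation converts the α-methylene aldehyde into the acid without moving either double bond, and the alkene scavenger traps HOCl so that the phenol and the ring alkene are not chlorinated.

**Compound list**

1 | 1,3-dithiane | C1CSCSC1 | starting material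
2 | 1-bromo-3-chloropropane | ClCCCBr | starting material
3 | 2-lithio-1,3-dithiane | [Li]C1SCCCS1 | intermediate
4 | 2-(3-chloropropyl)-1,3-dithiane | ClCCCC1SCCCS1 | intermediate
5 | (S)-(+)-carvone, (5S)-2-methyl-5-(prop-1-en-2-yl)cyclohex-2-en-1-one | C=C(C)[C@@H]1CC(=O)C(C)=CC1 | starting material
6 | 2-lithio-2-(3-chloropropyl)-1,3-dithiane | [Li]C1(CCCCl)SCCCS1 | intermediate
7 | lithium (3S,5S)-3-[2-(3-chloropropyl)-1,3-dithian-2-yl]-2-methyl-5-(prop-1-en-2-yl)cyclohex-1-en-1-olate (3,5-trans) | C=C(C)[C@@H]1CC(O[Li])=C(C)[C@H](C1)C2(CCCCl)SCCCS2 | intermediate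
8 | (5S,7S,10S)-4,4-(propane-1,3-diyldisulfanediyl)-15-nor-eudesm-11-en-9-one (cis-fused; 10-methyl, 5-H and 7-isopropenyl on one face) | C=C(C)[C@@H]1CC(=O)[C@@]2(C)CCCC3(SCCCS3)[C@H]2C1 | intermediate
9 | C9 hydrazone of 8 | C=C(C)[C@@H]1CC(=NN)[C@@]2(C)CCCC3(SCCCS3)[C@H]2C1 | intermediate
10 | (5S,7R,10R)-4,4-(propane-1,3-diyldisulfanediyl)-15-nor-eudesm-11-ene (cis-fused) | C=C(C)[C@@H]1CC[C@@]2(C)CCCC3(SCCCS3)[C@H]2C1 | intermediate
11 | (5S,7R,10R)-15-nor-eudesm-11-en-4-one (cis-fused, 5-epi) | C=C(C)[C@@H]1CC[C@@]2(C)CCCC(=O)[C@H]2C1 | intermediate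
12 | (5R,7R,10R)-15-nor-eudesm-11-en-4-one, (4aR,7R,8aR)-4a-methyl-7-(prop-1-en-2-yl)octahydronaphthalen-1(2H)-one (trans-fused) | C=C(C)[C@@H]1CC[C@@]2(C)CCCC(=O)[C@@H]2C1 | intermediate
13 | lithium (5R,7R,10S)-15-nor-eudesma-3,11-dien-4-olate | C=C(C)[C@@H]1CC[C@@]2(C)CCC=C(O[Li])[C@@H]2C1 | intermediate
14 | (5R,7R,10S)-15-nor-eudesma-3,11-dien-4-yl trifluoromethanesulfonate | C=C(C)[C@@H]1CC[C@@]2(C)CCC=C(OS(=O)(=O)C(F)(F)F)[C@@H]2C1 | intermediate
15 | (5R,7R,10S)-12-hydroxy-15-nor-eudesma-3,11(13)-dien-4-yl trifluoromethanesulfonate | C=C(CO)[C@@H]1CC[C@@]2(C)CCC=C(OS(=O)(=O)C(F)(F)F)[C@@H]2C1 | intermediate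
16 | (5R,7R,10S)-12-oxo-15-nor-eudesma-3,11(13)-dien-4-yl trifluoromethanesulfonate | C=C(C=O)[C@@H]1CC[C@@]2(C)CCC=C(OS(=O)(=O)C(F)(F)F)[C@@H]2C1 | intermediate
17 | (tributylstannyl)methanol | CCCC[Sn](CCCC)(CCCC)CO | starting material
18 | (5R,7R,10R)-15-hydroxyeudesma-3,11(13)-dien-12-al | C=C(C=O)[C@@H]1CC[C@@]2(C)CCC=C(CO)[C@@H]2C1 | intermediate
19 | (E)-p-coumaric acid | O=C(O)/C=C/c1ccc(O)cc1 | starting material
20 | (Z)-p-coumaric acid | O=C(O)/C=C\c1ccc(O)cc1 | intermediate
21 | (5R,7R,10R)-15-[(Z)-4-hydroxycinnamoyloxy]eudesma-3,11(13)-dien-12-al | C=C(C=O)[C@@H]1CC[C@@]2(C)CCC=C(COC(=O)/C=C\c3ccc(O)cc3)[C@@H]2C1 | intermediate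
22 | (5R,7R,10R)-15-[(Z)-4-hydroxycinnamoyloxy]eudesma-3,11(13)-dien-12-oic acid | C=C(C(=O)O)[C@@H]1CC[C@@]2(C)CCC=C(COC(=O)/C=C\c3ccc(O)cc3)[C@@H]2C1 | target

**Step count and risks**

Total: 10 steps. Longest linear sequence: 9 steps (steps 1–7, 9 and 10, from 1,3-dithiane; 8 from carvone).

Steps most likely to fail:

- Step 2. The hindered tertiary dithianyl anion may add 1,2 to the α-methyl enone, 6 may self-cyclise to the cyclobutane dithioketal, or the ring closure may be slow. Fallback, from 5 back to 8: make the C4–C5 bond with the unhindered parent anion and attach the three-carbon arm afterwards. 2-Lithio-1,3-dithiane 3 is added to 5 in THF/HMPA at −78 °C, and the resulting lithium enolate F1 is silylated in the flask with t-BuMe2SiCl to the tert-butyldimethylsilyl enol ether F2. n-BuLi (THF/HMPA, −30 °C) converts F2 into the lithio-dithiane F3, which is alkylated with 2 to the chloropropyl silyl enol ether F4. Anhydrous Bu4NF in THF then releases the tetrabutylammonium enolate F5, which closes ring A onto C10 on the same face and gives 8.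

- Step 4. The cis/trans equilibrium of the angular-methyl decalone is the least certain point of the route and may leave much 11. Fallback, from 11 (or an 11/12 mixture) back to 12: replace equilibration by kinetic protonation of the ring-fusion enolate. Me3SiCl and Et3N in DMF at 130 °C give the tetrasubstituted C4=C5 trimethylsilyl enol ether F6. MeLi in THF converts it into the lithium enolate F7, which is protonated at −78 °C with AcOH from the face anti to the axial C10 methyl group to give 12.

- Step 7. The α-hydroxy stannane transfers slowly and the triflate sits next to the ring-fusion carbon. Fallback, from 14 to 21: bring in C15 as a carbonyl carbon and oxidise the side chain last. Pd(OAc)2/dppp, CO (1 atm), MeOH and Et3N in DMF at 60 °C convert 14 into the methyl ester F8. i-Bu2AlH (CH2Cl2, −78 °C) gives the dienol F9, and Mitsunobu esterification with 20 gives the coumarate F10. SeO2 in dioxane at 80 °C then oxidises the isopropenyl methyl through the allylic alcohol F11 to 21; the ring alkene is deactivated by its allylic acyloxy group.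

**Further compounds**

F1 | step 2 | lithium (3S,5S)-3-(1,3-dithian-2-yl)-2-methyl-5-(prop-1-en-2-yl)cyclohex-1-en-1-olate | C=C(C)[C@@H]1CC(O[Li])=C(C)[C@H](C1)C2SCCCS2
F2 | step 2 | tert-butyldimethylsilyl enol ether of the carvone–dithiane 1,4-adduct | C=C(C)[C@@H]1CC(O[Si](C)(C)C(C)(C)C)=C(C)[C@H](C1)C2SCCCS2
F3 | step 2 | 2-lithio-dithiane derived from F2 | C=C(C)[C@@H]1CC(O[Si](C)(C)C(C)(C)C)=C(C)[C@H](C1)C2([Li])SCCCS2
F4 | step 2 | 2-(3-chloropropyl)dithiane silyl enol ether | C=C(C)[C@@H]1CC(O[Si](C)(C)C(C)(C)C)=C(C)[C@H](C1)C2(CCCCl)SCCCS2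
F5 | step 2 | tetrabutylammonium enolate of the chloropropyl adduct | CCCC[N+](CCCC)(CCCC)CCCC.C=C(C)[C@@H]1CC([O-])=C(C)[C@H](C1)C2(CCCCl)SCCCS2
F6 | step 4 | (7R,10R)-4-(trimethylsilyloxy)-15-nor-eudesma-4,11-diene | C=C(C)[C@@H]1CC[C@@]2(C)CCCC(O[Si](C)(C)C)=C2C1
F7 | step 4 | lithium (7R,10R)-15-nor-eudesma-4,11-dien-4-olate | C=C(C)[C@@H]1CC[C@@]2(C)CCCC(O[Li])=C2C1
F8 | step 7 | methyl (5R,7R,10R)-eudesma-3,11-dien-15-oate | C=C(C)[C@@H]1CC[C@@]2(C)CCC=C(C(=O)OC)[C@@H]2C1
F9 | step 7 | (5R,7R,10R)-eudesma-3,11-dien-15-ol | C=C(C)[C@@H]1CC[C@@]2(C)CCC=C(CO)[C@@H]2C1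
F10 | step 7 | (5R,7R,10R)-eudesma-3,11-dien-15-yl (Z)-4-hydroxycinnamate | C=C(C)[C@@H]1CC[C@@]2(C)CCC=C(COC(=O)/C=C\c3ccc(O)cc3)[C@@H]2C1
F11 | step 7 | (5R,7R,10R)-12-hydroxyeudesma-3,11(13)-dien-15-yl (Z)-4-hydroxycinnamate | C=C(CO)[C@@H]1CC[C@@]2(C)CCC=C(COC(=O)/C=C\c3ccc(O)cc3)[C@@H]2C1
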